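The saturated ring B of the aryltetralin is assembled by a (3+3) union. The benzylic carbon C4 and the ring-A carbon C8a of a 5-hydroxyvanillyl unit are joined to C3 and C1 of a three-carbon piece that is stored as an enantioenriched donor–acceptor cyclopropane. In one flask the para-phenoxide of ring C opens the strained C1–C3 bond, the released malonate carbon C3 adds to a quinone methide at C4, and acid then closes C8a onto C1. The step exploits the para-hydroxyl groups of rings A and C, which make C4 and C1 quinone-methide electrophiles, and the C8 hydroxyl/C6 methoxy pair that activates C8a. The precursor is a trisubstituted cyclopropane-1,1-diester plus a benzylic triacetate.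

Key step: step 6

Numbering used throughout: tetralin numbering of the target. C1 carries the guaiacyl ring C, C2 and C3 carry CH2OH, C4 is the benzylic CH2. Ring A is C4a–C5–C6(OMe)–C7(OH)–C8(OH)–C8a; ring B is C1–C4 with C4a and C8a.

Assumption: with the (S)-diarylprolinol silyl ether the bromomalonate should add to the Si face of the enal β-carbon, as for other cinnamaldehydes, so that 3 is (2R,3S); compounds 1, 2 and 6 are taken as purchasable.

Step 1
Reactants: 1 (E)-4-acetoxy-3-methoxycinnamaldehyde; 2 dimethyl bromomalonate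
Product: 3 dimethyl (2R,3S)-3-(4-acetoxy-3-methoxyphenyl)-2-formylcyclopropane-1,1-dicarboxylate
Conditions: (S)-α,α-diphenylprolinol trimethylsilyl ether (10 mol %), 2,6-lutidine, CH2Cl2, 0 °C → rt
Reagents that add atoms: none
Why: Organocatalytic Michael-initiated ring closure (iminium then enamine catalysis): the bromomalonate should add to the enal β-carbon on the face away from the diphenyl(silyloxy)methyl group and the enamine then displaces bromide, which sets the future C2 as R in the trans-cyclopropane.

Step 2
Reactants: 3 dimethyl (2R,3S)-3-(4-acetoxy-3-methoxyphenyl)-2-formylcyclopropane-1,1-dicarboxylate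
Product: 4 dimethyl (2R,3S)-3-(4-acetoxy-3-methoxyphenyl)-2-(hydroxymethyl)cyclopropane-1,1-dicarboxylate
Conditions: BH3·THF, THF, −20 → 0 °C; MeOH quench
Reagents that add atoms: none
Why: Chemoselective borane reduction of the aldehyde beside esters; the neutral boron alkoxide should avoid lactonisation onto the cis ester and loss of the aryl acetate, and no stereocentre is touched.

Step 3
Reactants: 4 dimethyl (2R,3S)-3-(4-acetoxy-3-methoxyphenyl)-2-(hydroxymethyl)cyclopropane-1,1-dicarboxylate
Product: 5 dimethyl (2R,3S)-3-(4-acetoxy-3-methoxyphenyl)-2-[(pivaloyloxy)methyl]cyclopropane-1,1-dicarboxylate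
Conditions: pivaloyl chloride, pyridine, DMAP (cat.), CH2Cl2, 0 °C (crude 4 used directly)
Reagents that add atoms: pivaloyl chloride, CC(C)(C)C(=O)Cl
Why: DMAP-catalysed O-acylation; the pivalate should withstand the carbonate, acid and Krapcho conditions that follow and is removed by the final hydride reduction.

Step 4
Reactants: 6 3,4-dihydroxy-5-methoxybenzaldehyde (5-hydroxyvanillin)
Product: 7 5-(hydroxymethyl)-3-methoxybenzene-1,2-diol
Conditions: NaBH4, MeOH, 0 °C
Reagents that add atoms: none
Why: Borohydride reduction of an aryl aldehyde to the benzylic alcohol.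

Step 5
Reactants: 7 5-(hydroxymethyl)-3-methoxybenzene-1,2-diol
Product: 8 3,4-diacetoxy-5-methoxybenzyl acetate
Conditions: Ac2O, pyridine, DMAP (cat.), CH2Cl2, 0 °C → rt
Reagents that add atoms: acetic anhydride, CC(=O)OC(C)=O
Why: Peracetylation; the 4-acetoxybenzyl acetate unit is a bench-stable precursor of the para-quinone methide of ring A.

Step 6
Reactants: 5 dimethyl (2R,3S)-3-(4-acetoxy-3-methoxyphenyl)-2-[(pivaloyloxy)methyl]cyclopropane-1,1-dicarboxylate; 8 3,4-diacetoxy-5-methoxybenzyl acetate
Product: 11 dimethyl (3R,4S)-5,6-dihydroxy-4-(4-hydroxy-3-methoxyphenyl)-7-methoxy-3-[(pivaloyloxy)methyl]-3,4-dihydronaphthalene-2,2(1H)-dicarboxylate, via methoxy malonate 9 (not isolated), via benzylated malonate 10 (not isolated)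
Conditions: K2CO3, MeOH/THF, 40 °C; then 8 added slowly, 0 °C → rt; then HCl (4 M in dioxane, excess), 40 °C
Reagents that add atoms: none
Why: Proposed new method: K2CO3 in MeOH strips the aryl acetates; the para-phenoxide of ring C then pushes open the strained C1–C3 bond of 5 to a quinone methide/malonate pair that MeOH caps at C1 (9), the malonate carbon C3 adds 1,6 to the quinone methide that 8 releases by loss of its benzylic acetate (C3–C4, 10), and HCl finally ionises the C1–OMe ether so that ring A attacks C1 through C8a (C8a–C1). The closest known reactions are nucleophilic ring opening of donor–acceptor cyclopropanes (here triggered by the phenoxide instead of a Lewis acid), malonate alkylation by quinone methides from 4-acetoxybenzyl acetates, and the acid-mediated Friedel–Crafts cyclisation of 4-hydroxybenzylic ethers to aryltetralins; the one-flask relay of the three is new. Ring B closes in a 6-exo-trig Friedel–Crafts mode on the protonated quinone methide of ring C. C1 is the only new stereocentre: in the chair transition state the guaiacyl group should go equatorial, trans to the equatorial CH2OPiv group at C2, because an axial aryl would clash 1,3-diaxially with the axial ester on C3, so C2 (from step 1) relays its configuration while the old C1 configuration of 5 is erased. The step needs closure at C8a and not at C5, which the substrate should secure because C8a is para to the C6 methoxy group and ortho to the small free C8 hydroxyl while C5 is screened by the C6 methoxy group that the C7 oxygen buttresses towards it; it also needs the malonate to outrun C-benzylation of the phenoxide rings, which the pre-formed, far more nucleophilic malonate anion and slow addition of 8 should secure.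

Step 7
Reactants: 11 dimethyl (3R,4S)-5,6-dihydroxy-4-(4-hydroxy-3-methoxyphenyl)-7-methoxy-3-[(pivaloyloxy)methyl]-3,4-dihydronaphthalene-2,2(1H)-dicarboxylate
Product: 13 methyl (2R,3R,4S)-5,6-dihydroxy-4-(4-hydroxy-3-methoxyphenyl)-7-methoxy-3-[(pivaloyloxy)methyl]-1,2,3,4-tetrahydronaphthalene-2-carboxylate, via 2-epimer 12 (not isolated)
Conditions: LiCl, H2O, DMSO, 140 °C, argon; then DBU, 60 °C
Reagents that add atoms: none
Why: Krapcho dealkoxycarbonylation (chloride demethylation, loss of CO2) followed by base equilibration of the enolisable ester carbon (C3 of the target), which should place the ester equatorial and trans to the CH2OPiv group at C2 under thermodynamic control.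

Step 8
Reactants: 13 methyl (2R,3R,4S)-5,6-dihydroxy-4-(4-hydroxy-3-methoxyphenyl)-7-methoxy-3-[(pivaloyloxy)methyl]-1,2,3,4-tetrahydronaphthalene-2-carboxylate
Product: 14 (1S,2R,3R)-1-(4-hydroxy-3-methoxyphenyl)-2,3-bis(hydroxymethyl)-6-methoxy-1,2,3,4-tetrahydronaphthalene-7,8-diol
Conditions: LiAlH4 (excess), THF, 0 °C → reflux; aq. HCl work-up
Reagents that add atoms: none
Why: Hydride reduction of the methyl ester and reductive cleavage of the pivalate in the same operation should give both primary alcohols without touching the three stereocentres.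

Compound list
1 | (E)-4-acetoxy-3-methoxycinnamaldehyde | CC(=O)Oc1ccc(/C=C/C=O)cc1OC | starting material
2 | dimethyl bromomalonate | COC(=O)C(Br)C(=O)OC | starting material
3 | dimethyl (2R,3S)-3-(4-acetoxy-3-methoxyphenyl)-2-formylcyclopropane-1,1-dicarboxylate | O=C[C@@H]1[C@@H](c2ccc(OC(C)=O)c(OC)c2)C1(C(=O)OC)C(=O)OC | intermediate
4 | dimethyl (2R,3S)-3-(4-acetoxy-3-methoxyphenyl)-2-(hydroxymethyl)cyclopropane-1,1-dicarboxylate | OC[C@@H]1[C@@H](c2ccc(OC(C)=O)c(OC)c2)C1(C(=O)OC)C(=O)OC | intermediate
5 | dimethyl (2R,3S)-3-(4-acetoxy-3-methoxyphenyl)-2-[(pivaloyloxy)methyl]cyclopropane-1,1-dicarboxylate | CC(C)(C)C(=O)OC[C@@H]1[C@@H](c2ccc(OC(C)=O)c(OC)c2)C1(C(=O)OC)C(=O)OC | intermediate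
6 | 3,4-dihydroxy-5-methoxybenzaldehyde (5-hydroxyvanillin) | O=Cc1cc(O)c(O)c(OC)c1 | starting material
7 | 5-(hydroxymethyl)-3-methoxybenzene-1,2-diol | OCc1cc(O)c(O)c(OC)c1 | intermediate
8 | 3,4-diacetoxy-5-methoxybenzyl acetate | CC(=O)OCc1cc(OC(C)=O)c(OC(C)=O)c(OC)c1 | intermediate
9 | dimethyl 2-[(2R)-1-(4-hydroxy-3-methoxyphenyl)-1-methoxy-3-(pivaloyloxy)propan-2-yl]malonate (both C1 epimers) | COC(=O)C(C(=O)OC)[C@H](COC(=O)C(C)(C)C)C(OC)c1ccc(O)c(OC)c1 | intermediate
10 | dimethyl 2-(3,4-dihydroxy-5-methoxybenzyl)-2-[(2R)-1-(4-hydroxy-3-methoxyphenyl)-1-methoxy-3-(pivaloyloxy)propan-2-yl]malonate (both C1 epimers) | COC(=O)C(Cc1cc(O)c(O)c(OC)c1)(C(=O)OC)[C@H](COC(=O)C(C)(C)C)C(OC)c1ccc(O)c(OC)c1 | intermediate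
11 | dimethyl (3R,4S)-5,6-dihydroxy-4-(4-hydroxy-3-methoxyphenyl)-7-methoxy-3-[(pivaloyloxy)methyl]-3,4-dihydronaphthalene-2,2(1H)-dicarboxylate | COc1cc([C@H]2c3c(cc(OC)c(O)c3O)CC(C(=O)OC)(C(=O)OC)[C@@H]2COC(=O)C(C)(C)C)ccc1O | intermediate
12 | methyl (2S,3R,4S)-5,6-dihydroxy-4-(4-hydroxy-3-methoxyphenyl)-7-methoxy-3-[(pivaloyloxy)methyl]-1,2,3,4-tetrahydronaphthalene-2-carboxylate | COc1cc([C@H]2c3c(cc(OC)c(O)c3O)C[C@H](C(=O)OC)[C@@H]2COC(=O)C(C)(C)C)ccc1O | intermediate
13 | methyl (2R,3R,4S)-5,6-dihydroxy-4-(4-hydroxy-3-methoxyphenyl)-7-methoxy-3-[(pivaloyloxy)methyl]-1,2,3,4-tetrahydronaphthalene-2-carboxylate | COc1cc([C@H]2c3c(cc(OC)c(O)c3O)C[C@@H](C(=O)OC)[C@@H]2COC(=O)C(C)(C)C)ccc1O | intermediate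
14 | (1S,2R,3R)-1-(4-hydroxy-3-methoxyphenyl)-2,3-bis(hydroxymethyl)-6-methoxy-1,2,3,4-tetrahydronaphthalene-7,8-diol | COc1cc([C@H]2c3c(cc(OC)c(O)c3O)C[C@@H](CO)[C@@H]2CO)ccc1O | target

Total step count: 8. Longest linear sequence: 6 steps (steps 1, 2, 3, 6, 7, 8 from compound 1).

Steps most likely to fail

1. Step 6 (Proposed new method). The ring opening may be slow, so that the quinone methide from 8 is consumed by irreversible C-benzylation of phenoxide ring carbons (self-condensation) before the malonate captures it. Ring closure may also take place at C5 instead of C8a, or the C1 cation may eliminate to a styrene and scramble C2. Fallback, from 5 back to 11 by three isolated steps of known types: Sc(OTf)3-catalysed methanolysis of the donor–acceptor cyclopropane (MeOH, 50 °C) should give the ring-opened ether dimethyl 2-[(2R)-1-(4-acetoxy-3-methoxyphenyl)-1-methoxy-3-(pivaloyloxy)propan-2-yl]malonate F1 with the aryl acetate intact. F1 and 8 are then joined with K2CO3 in MeOH (quinone-methide alkylation of the stoichiometric malonate, with loss of the aryl acetate) to give 10, which is isolated and purified. Compound 10 is closed to 11 in formic acid at room temperature, where the Friedel–Crafts step can be optimised on its own.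

2. Step 7. At 140 °C the free phenoxides may be O-methylated by the chloromethane that the Krapcho reaction releases, the catecholate may be oxidised, and equilibration at the ester carbon may stay incomplete. Fallback, from 11 to 14, bypassing 13: the three phenols are first pivaloylated (pivaloyl chloride, pyridine, DMAP) to dimethyl (3R,4S)-7-methoxy-4-[3-methoxy-4-(pivaloyloxy)phenyl]-5,6-bis(pivaloyloxy)-3-[(pivaloyloxy)methyl]-3,4-dihydronaphthalene-2,2(1H)-dicarboxylate F2. Krapcho dealkoxycarbonylation and DBU equilibration on this protected compound should give methyl (2R,3R,4S)-7-methoxy-4-[3-methoxy-4-(pivaloyloxy)phenyl]-5,6-bis(pivaloyloxy)-3-[(pivaloyloxy)methyl]-1,2,3,4-tetrahydronaphthalene-2-carboxylate F3. The LiAlH4 conditions of step 8 then cleave all four pivalates and reduce the ester, giving 14 with no extra deprotection step.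

3. Step 1. A base-mediated, uncatalysed Michael-initiated ring closure may erode the enantiomeric purity, and acyl transfer from the aryl acetate to the amine catalyst may stop turnover. Fallback, from 1 back to 3, separating the C–C bond formation from the ring closure: conjugate addition of dimethyl malonate to 1 with the same diarylprolinol silyl ether and no stoichiometric base should give dimethyl 2-[(1R)-1-(4-acetoxy-3-methoxyphenyl)-3-oxopropyl]malonate F4. Iodine and DBU in CH2Cl2 then iodinate the malonate carbon and close the ring through the aldehyde enolate to the trans-cyclopropane 3.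

Further compounds
F1 | step 6 | dimethyl 2-[(2R)-1-(4-acetoxy-3-methoxyphenyl)-1-methoxy-3-(pivaloyloxy)propan-2-yl]malonate | COC(=O)C(C(=O)OC)[C@H](COC(=O)C(C)(C)C)C(OC)c1ccc(OC(C)=O)c(OC)c1
F2 | step 7 | dimethyl (3R,4S)-7-methoxy-4-[3-methoxy-4-(pivaloyloxy)phenyl]-5,6-bis(pivaloyloxy)-3-[(pivaloyloxy)methyl]-3,4-dihydronaphthalene-2,2(1H)-dicarboxylate | COc1cc([C@H]2c3c(cc(OC)c(OC(=O)C(C)(C)C)c3OC(=O)C(C)(C)C)CC(C(=O)OC)(C(=O)OC)[C@@H]2COC(=O)C(C)(C)C)ccc1OC(=O)C(C)(C)C
F3 | step 7 | methyl (2R,3R,4S)-7-methoxy-4-[3-methoxy-4-(pivaloyloxy)phenyl]-5,6-bis(pivaloyloxy)-3-[(pivaloyloxy)methyl]-1,2,3,4-tetrahydronaphthalene-2-carboxylate | COc1cc([C@H]2c3c(cc(OC)c(OC(=O)C(C)(C)C)c3OC(=O)C(C)(C)C)C[C@@H](C(=O)OC)[C@@H]2COC(=O)C(C)(C)C)ccc1OC(=O)C(C)(C)C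
F4 | step 1 | dimethyl 2-[(1R)-1-(4-acetoxy-3-methoxyphenyl)-3-oxopropyl]malonate | O=CC[C@@H](c1ccc(OC(C)=O)c(OC)c1)C(C(=O)OC)C(=O)OC
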